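- At early times in the theta run substrate disappears fast, so the question is what stands in a new flask much later.

in all of them: substrate 0.055 M

|  | reagent | remark | time |
|---|---|---|---|
| theta | 6 equiv | run made earlier |  |
| flask | 4.00 equiv |  | 10 h |
theta run (percent of the substrate charged)

| time / h | substrate / % | target / % | isomer of the product / % |
|---|---|---|---|
| 0.417 | 0.9 | 83.2 | 15.1 |
| 1.00 | 0 | 66.4 | 31.5 |
| 2.00 | 0 | 61.2 | 38.2 |
| 3.00 | 0 | 67.1 | 36.3 |

(standard deviation of a reading: 1 percentage point)
- steps under discussion: substrate + reagent + target -> 2 target; substrate + reagent -> target; target <-> isomer of the product
- the reaction counts as stopped when no species that holds the substrate changes by six tenths of a point or more over the second half of the time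
* which holds at 10 h: what has brought the reaction to rest, or that it has not come to rest (forward and back rates have come level / it is still moving / the reagent has run out first / all of the substrate has reacted)
* part of the substrate gone at 10 h
* the target standing at 10 h, as a percentage of the substrate charged
* the isomer of the product standing at 10 h, as a percentage of the substrate charged

- The theta run looks contradictory: substrate reads 0.9% at 0.417 h, yet target goes on falling, from 83.2% to 61.2% at 2.00 h.
- It clears up by reckoning. Target and isomer of the product sum to 99.4% at 2.00 h, and the isomer reading rises from 15.1% to 38.2% over the same stretch, so target is turning into isomer.
- For a first-order exchange, the gap between c(isomer) and its resting value shrinks as exp(−λt). Taking the mean of the last two readings, 37.3%, as that resting value, the gaps at 0.417 h and 1.00 h give λ = 2.31 h⁻¹. Read off these scattered points, that is a half-life of about 0.300 h, far shorter than 10 h.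
- So carry one number, the resting share, meaning target divided by target plus isomer once the exchange has stopped moving. The last two readings put it at 63.3%.
- My reckoning for the flask: each step that uses substrate takes one reagent per substrate, and 4.00 equiv is more than that, so substrate is the limiting reagent. If the rate is first order in reagent, substrate reaches the same low reading near 0.626 h, well before 10 h. I expect target at 63.3%, isomer at 36.7%, and a stop through substrate being used up.
- The forecast gives 100% of the substrate gone, target 63% and isomer 37%, and for the ending says “forward and back rates have come level”, which differs from my ending.
- The flask gives: all of the substrate has reacted; 100% gone, target 64.1%, isomer 35.9%.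

    substrate + reagent + target → 2 target (k = 36.0 L² mol⁻² min⁻¹)
    substrate + reagent → target (k = 1.30 × 10⁻⁴ L mol⁻¹ min⁻¹)
    target ⇌ isomer of the product (K = 0.560, k = 0.0230 min⁻¹)

- The flask parts from the forecast on the ending: 0% of the charged substrate stands against 75% of the charged reagent. In the flask the half-life of target by the forward exchange step alone is 0.50 h, short against 10 h. The resting share times the substrate gone gives 63.3% of target in this flask. In the neighbouring flask with 1.00 equiv of reagent, 3.03% of the substrate stands at the end, so the share gives 61.4%, and that flask holds 62.2%.

The runs come from a simulation with made-up constants, and the scatter is random.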